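Retrosynthesis: the C8 glycidate, the epoxide oxygen, C13 and the C9 acetate are removed to reach a C9 ketone. Then C9–C10 and C1–C2 are cut (re-forming C2–C9), then C4=C5, C9–C2 and C7–C11, which leads back to diacetone-D-glucose.
Enabling feature: in the ten-membered carbocycle, C10(CO2Me)=C1H lies between the oxygen-bearing C9 and the methylene C2, so it is a propiolate inserted into the α-bond of a ketone. The 4,5-epoxide is cis, so its parent C4=C5 alkene fits an eight-membered ring.
Ring order forward: furanose template, then the 6,12-γ-lactone, then the cyclooctene (metathesis at C4=C5), then the bicyclo[6.2.0]decene, then the ten-membered ring, then the epoxide.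
Stereochemistry: C6 and C8 are C2 and C4 of D-glucose. C7 comes from convex-face hydrogenation, C9 from ketone reduction, C4/C5 from peripheral epoxidation, and the glycidate centre from (R)-2-methylglycidol.
The ring-cis C10=C1 geometry comes from equilibration of the alkylidene keto ester.

Key step: step 13

Remark: germacrane numbering (C1–C14) is used throughout. Glucose C1–C5 become C5, C6, C7, C8 and C9. The target SMILES is read as 4R,5S (cis epoxide), 6R,7R (cis lactone), 8S, 9S, glycidate 2S, with C9 and C2 cis on C10=C1.

Step 1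
Reactants: 1 1,2:5,6-di-O-isopropylidene-α-D-glucofuranose
Product: 2 1,2:5,6-di-O-isopropylidene-α-D-ribo-hexofuranos-3-ulose
Conditions: TEMPO (1 mol %), KBr (10 mol %), NaOCl, NaHCO3, CH2Cl2/H2O, 0 °C
Reagents that add atoms: none
Why: Oxoammonium (Anelli-type) oxidation of the only free hydroxyl gives the known 3-ulose, and both acetonides are inert to the buffered two-phase medium.

Step 2
Reactants: 2 3-ulose
Product: 3 3-deoxy-3-C-(ethoxycarbonylmethylidene)-1,2:5,6-di-O-isopropylidene-α-D-ribo-hexofuranose (E/Z mixture)
Conditions: Ph3P=CHCO2Et, CH2Cl2, 40 °C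
Reagents that add atoms: ethyl (triphenylphosphoranylidene)acetate CCOC(=O)C=P(c1ccccc1)(c1ccccc1)c1ccccc1
Why: Wittig olefination with the stabilised ylide needs no added base, so the flanking centres are not epimerised, and the alkene geometry is irrelevant because step 3 removes it.

Step 3
Reactants: 3 enoate
Product: 4 3-deoxy-3-C-(ethoxycarbonylmethyl)-1,2:5,6-di-O-isopropylidene-α-D-allofuranose
Conditions: H2 (1 atm), Pd/C, EtOAc, rt
Reagents that add atoms: none
Why: Heterogeneous hydrogenation delivers hydrogen to the convex β face of the furanose–dioxolane bicycle, which pushes the CH2CO2Et branch to the α face and sets C7 cis to both C6–O and C8–O.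

Step 4
Reactants: 4 allo ester
Product: 5 3-deoxy-3-C-(ethoxycarbonylmethyl)-1,2-O-isopropylidene-α-D-ribo-pentodialdo-1,4-furanose
Conditions: H5IO6, EtOAc, rt
Reagents that add atoms: none
Why: Periodic acid hydrolyses the more labile terminal acetonide and cleaves the freed glycol in the same flask (Malaprade cleavage), turning sugar C5 into the C9 aldehyde while the 1,2-acetonide and the ester survive.

Step 5
Reactants: 5 C9 aldehyde; 6 4-bromo-2-methylbut-1-ene
Product: 8 C9 carbinol carrying the 3-methylbut-3-enyl chain C2–C4 (both C9 epimers), via homomethallylmagnesium bromide 7 (not isolated)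
Conditions: 6, Mg, THF; then 5, THF, −78 °C; aqueous quench at −78 °C
Reagents that add atoms: magnesium [Mg] (in 7 only)
Why: Grignard addition is far faster at the aldehyde than at the ethyl ester at −78 °C, and the uncontrolled C9 carbinol centre is erased in step 6.

Step 6
Reactants: 8 C9 carbinol
Product: 9 C9 ketone (furanose 1,2-acetonide with ethyl ester branch)
Conditions: Dess–Martin periodinane, CH2Cl2, 0 °C to rt
Reagents that add atoms: none
Why: Neutral Dess–Martin oxidation converges both epimers on one α-alkoxy ketone without epimerising C8 or touching the 1,1-disubstituted alkene.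

Step 7
Reactants: 9 C9 ketone
Product: 11 open-chain 6,12-γ-lactone with C5 as 1,3-dithiane and free C8 hydroxyl, via bicyclic lactol 10 (not isolated)
Conditions: AcOH/H2O 4:1, 85 °C; evaporate with toluene; HS(CH2)3SH, BF3·OEt2 (0.3 equiv), CH2Cl2, −40 °C
Reagents that add atoms: water O; propane-1,3-dithiol SCCCS
Why: Acetal hydrolysis frees C6–OH, which lactonises on the cis ester while O8 is still locked in the furanose ring, so only the 6,12-lactone forms; thioacetalisation of the lactol (much faster than of the hindered ketone) then opens the ring without ever forming an alkoxide that could translactonise.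

Step 8
Reactants: 11 C8 alcohol
Product: 12 C8 tert-butyldimethylsilyl ether
Conditions: TBSOTf, 2,6-lutidine, CH2Cl2, −78 to 0 °C
Reagents that add atoms: tert-butyldimethylsilyl triflate CC(C)(C)[Si](C)(C)OS(=O)(=O)C(F)(F)F
Why: Silyl triflate with a hindered pyridine base caps the α-ketol hydroxyl quickly under non-alkoxide conditions, so neither acyl migration to O8 nor an α-ketol shift should intervene.

Step 9
Reactants: 12 dithiane
Product: 13 C5 aldehyde
Conditions: MeI, CaCO3, MeCN/H2O 9:1, 45 °C
Reagents that add atoms: water O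
Why: Alkylative dithiane hydrolysis is neutral and spares the silyl ether, ketone, lactone and alkene.

Step 10
Reactants: 13 C5 aldehyde
Product: 14 diene: cis-4,5-disubstituted γ-lactone with C6 vinyl and C8(OTBS)–C9(=O)–CH2CH2C(CH3)=CH2 arm
Conditions: RhCl(PPh3)3 (3 mol %), PPh3, Me3SiCHN2, i-PrOH, THF, rt
Reagents that add atoms: trimethylsilyldiazomethane C[Si](C)(C)C=[N+]=[N-]
Why: Rhodium-catalysed methylenation releases salt-free Ph3P=CH2 slowly in a neutral medium; this Wittig variant olefinates aldehydes in the presence of ketones and does not epimerise the α-acyloxy centre C6.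

Step 11
Reactants: 14 diene
Product: 15 lactone-fused (Z)-4-methylcyclooct-4-enone (C9 ketone, C8 OTBS, cis 6,12-lactone)
Conditions: second-generation Hoveyda–Grubbs catalyst (10 mol %), 1,4-benzoquinone (20 mol %), toluene (1 mM), 100 °C
Reagents that add atoms: none
Why: In this ring-closing metathesis the catalyst loads on the monosubstituted vinyl group and closes on the 1,1-disubstituted alkene, the cis arms on the γ-lactone hold the termini close, and an eight-membered ring can hold only the ring-cis C4=C5 alkene.

Step 12
Reactants: 15 cyclooctenone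
Product: 16 C9=C2 tert-butyldimethylsilyl enol ether (ring-cis, skipped diene with C4=C5)
Conditions: TBSOTf, Et3N, CH2Cl2, 0 °C
Reagents that add atoms: tert-butyldimethylsilyl triflate CC(C)(C)[Si](C)(C)OS(=O)(=O)C(F)(F)F
Why: Soft enolisation silylates the ketone oxygen but not the lactone, and the amine then removes the open C2 proton rather than the tertiary C8 proton buried between the silyl ether and C7, which fixes where the two carbons will enter.

Step 13
Reactants: 16 silyl enol ether; 17 methyl propiolate
Product: 19 ten-membered 9-siloxy-9(10),1(2)-diene 10-carboxylate (C8 cis to C1 on C9=C10; C1=C2 trans), via bicyclodecene cyclobutene 18 (not isolated)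
Conditions: 17 (2 equiv), EtAlCl2 (40 mol %), CH2Cl2, −78 to −20 °C; Et3N quench, filtration; toluene, 70 °C
Reagents that add atoms: none
Why: The aluminium-bound propiolate is attacked at its β-carbon (future C1) by enol-ether carbon C2, and the resulting allenolate closes through its α-carbon C10 on the silyloxocarbenium carbon C9; this is the stepwise Lewis-acid [2+2] cycloaddition known for silyl enol ethers and propiolates. The four-membered ring forms by 4-exo-trig closure and is necessarily cis-fused, so C2 and C9 of 18 need no control, and both become trigonal again in the next event. Warming triggers conrotatory 4π electrocyclic opening that cleaves C2–C9, so the ten-membered ring arises by two-carbon ring enlargement and not by end-to-end cyclisation. The step needs chemoselectivity for C9=C2 over the trisubstituted C4=C5, which the far higher nucleophilicity of the enol ether at low temperature secures, and regiochemistry, which the polarity of both partners dictates. It also needs torquoselectivity: the siloxy donor rotates outward, which puts C8 cis to C1 and makes C1=C2 trans, a pattern a ten-membered ring accommodates. The ethylaluminium reagent also scavenges adventitious acid and so protects the skipped diene, and the opening temperature is kept low to disfavour a [1,5]-hydrogen shift from C8.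

Step 14
Reactants: 19 siloxydiene ester
Product: 21 C11 dimethylaminomethyl lactone (CH2NMe2 syn to H7), via lithium lactone enolate 20 (not isolated)
Conditions: LDA, THF, −78 °C; CH2=NMe2+ I−, −78 to 0 °C
Reagents that add atoms: dimethylmethylideneammonium iodide C=[N+](C)C.[I-]; lithium diisopropylamide CC(C)[N-]C(C)C.[Li+] (lithium in 20 only)
Why: With the ketone masked as its enol ether, the lactone CH2 is the most accessible acidic site, so a Mannich-type aminomethylation with Eschenmoser's salt installs C13 anti to the C8 branch; this centre is erased in step 21.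

Step 15
Reactants: 21 Mannich base
Product: 23 C9 ketone with conjugated ring-cis C10=C1 alkylidene ester, via deconjugated keto ester 22 (not isolated)
Conditions: TBAF (1.0 equiv), AcOH (1.2 equiv), THF, −20 °C; then Et3N (0.2 equiv), CH2Cl2, rt
Reagents that add atoms: none
Why: Buffered fluoride cleaves the electronically activated dienol silyl ether well before the hindered C8 silyl ether, and amine-catalysed prototropic equilibration moves the alkene into conjugation with both carbonyls and settles it in the less strained geometry with C9 and C2 cis.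

Step 16
Reactants: 23 alkylidene keto ester
Product: 24 9S allylic alcohol (C9–OH trans to C8–O)
Conditions: NaBH4, CeCl3·7H2O, MeOH, −78 °C
Reagents that add atoms: none
Why: Luche reduction is 1,2-selective on alkylidene keto esters, polar Felkin–Anh attack anti to the C8–OSi bond from the ring periphery (Re face of C9) should give the 9S carbinol, and the amine-masked methylene lactone cannot be reduced by borohydride.

Step 17
Reactants: 24 allylic alcohol
Product: 25 C9 acetate
Conditions: Ac2O, pyridine, DMAP (5 mol %), CH2Cl2, 0 °C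
Reagents that add atoms: acetic anhydride CC(=O)OC(C)=O
Why: Standard nucleophile-catalysed acetylation of the only free hydroxyl.

Step 18
Reactants: 25 acetate
Product: 26 C8 alcohol
Conditions: HF·pyridine, pyridine, THF, 0 °C to rt
Reagents that add atoms: none
Why: Acidic fluoride desilylation avoids the alkoxide that would trigger O9-to-O8 acetyl migration or translactonisation, and it is run before the acid-sensitive epoxide exists.

Step 19
Reactants: 27 (R)-2-methylglycidol
Product: 28 (S)-2-methyloxirane-2-carboxylic acid
Conditions: RuCl3·xH2O (2 mol %), NaIO4, CCl4/MeCN/H2O, rt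
Reagents that add atoms: sodium periodate [Na+].[O-]I(=O)(=O)=O
Why: Catalytic ruthenium tetroxide oxidation takes epoxy alcohols to glycidic acids without touching the quaternary centre; the descriptor changes from R to S only because the substituent priorities change.

Step 20
Reactants: 26 C8 alcohol; 28 (S)-2-methylglycidic acid
Product: 30 C8 (S)-2-methylglycidate, via mixed aroyl anhydride 29 (not isolated)
Conditions: 2-methyl-6-nitrobenzoic anhydride, DMAP, Et3N, CH2Cl2, rt
Reagents that add atoms: 2-methyl-6-nitrobenzoic anhydride Cc1cccc([N+](=O)[O-])c1C(=O)OC(=O)c1c(C)cccc1[N+](=O)[O-] (aroyl group in 29 only)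
Why: Shiina esterification acylates hindered secondary alcohols quickly under weakly basic conditions, and the acid has no α-hydrogen, so its stereocentre cannot racemise.

Step 21
Reactants: 30 glycidate
Product: 32 α-methylene-γ-lactone (4,5-deoxy target), via trimethylammonium iodide 31 (not isolated)
Conditions: MeI, THF, rt; then saturated aqueous NaHCO3/CH2Cl2, rt
Reagents that add atoms: iodomethane CI (in 31 only)
Why: Quaternisation followed by mild-base β-elimination (Hofmann type, E1cB) is the standard unmasking of Mannich bases to α-methylene lactones and is too mild to disturb the acetate, glycidate or enoate.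

Step 22
Reactants: 32 α-methylene lactone
Product: 33 target CNP0274195.1
Conditions: mCPBA, NaHCO3, CH2Cl2, 0 °C
Reagents that add atoms: 3-chloroperbenzoic acid O=C(OO)c1cccc(Cl)c1
Why: Prilezhaev epoxidation picks the only electron-rich alkene (C4=C5), and allylic 1,3-strain holds H6 in the alkene plane so that C7 and C2 shield one face and peracid attack from the open periphery gives the cis 4R,5S epoxide.

Compound list
1 | 1,2:5,6-di-O-isopropylidene-α-D-glucofuranose | CC1(C)OC[C@@H](O1)[C@H]2O[C@@H]3OC(C)(C)O[C@@H]3[C@H]2O | starting material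
2 | 1,2:5,6-di-O-isopropylidene-α-D-ribo-hexofuranos-3-ulose | CC1(C)OC[C@@H](O1)[C@H]2O[C@@H]3OC(C)(C)O[C@@H]3C2=O | intermediate
3 | 3-C-(ethoxycarbonylmethylidene) derivative, E/Z mixture | CC1(C)OC[C@@H](O1)[C@H]2O[C@@H]3OC(C)(C)O[C@@H]3C2=CC(=O)OCC | intermediate
4 | 3-deoxy-3-C-(ethoxycarbonylmethyl)-1,2:5,6-di-O-isopropylidene-α-D-allofuranose | CC1(C)OC[C@@H](O1)[C@H]2O[C@@H]3OC(C)(C)O[C@@H]3[C@@H]2CC(=O)OCC | intermediate
5 | 3-deoxy-3-C-(ethoxycarbonylmethyl)-1,2-O-isopropylidene-α-D-ribo-pentodialdo-1,4-furanose | O=C[C@H]1O[C@@H]2OC(C)(C)O[C@@H]2[C@@H]1CC(=O)OCC | intermediate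
6 | 4-bromo-2-methylbut-1-ene | C=C(C)CCBr | starting material
7 | (3-methylbut-3-en-1-yl)magnesium bromide | C=C(C)CC[Mg]Br | intermediate
8 | C9 carbinol, both C9 epimers (centre left open, erased in step 6) | C=C(C)CCC(O)[C@H]1O[C@@H]2OC(C)(C)O[C@@H]2[C@@H]1CC(=O)OCC | intermediate
9 | C9 ketone on the furanose 1,2-acetonide | C=C(C)CCC(=O)[C@H]1O[C@@H]2OC(C)(C)O[C@@H]2[C@@H]1CC(=O)OCC | intermediate
10 | bicyclic lactol: 6,12-lactone cis-fused to the furanose, anomers | C=C(C)CCC(=O)[C@H]1OC(O)[C@@H]2OC(=O)C[C@H]12 | intermediate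
11 | open-chain lactone, C5 1,3-dithiane, free C8–OH | C=C(C)CCC(=O)[C@@H](O)[C@H]1CC(=O)O[C@H]1C1SCCCS1 | intermediate
12 | C8 TBS ether of 11 | C=C(C)CCC(=O)[C@@H](O[Si](C)(C)C(C)(C)C)[C@H]1CC(=O)O[C@H]1C1SCCCS1 | intermediate
13 | C5 aldehyde | C=C(C)CCC(=O)[C@@H](O[Si](C)(C)C(C)(C)C)[C@H]1CC(=O)O[C@H]1C=O | intermediate
14 | metathesis diene | C=C(C)CCC(=O)[C@@H](O[Si](C)(C)C(C)(C)C)[C@H]1CC(=O)O[C@H]1C=C | intermediate
15 | lactone-fused (Z)-cyclooctenone | C/C1=C/[C@@H]2OC(=O)C[C@@H]2[C@H](O[Si](C)(C)C(C)(C)C)C(=O)CC1 | intermediate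
16 | C9=C2 TBS enol ether | C/C1=C/[C@@H]2OC(=O)C[C@@H]2[C@H](O[Si](C)(C)C(C)(C)C)/C(O[Si](C)(C)C(C)(C)C)=C\C1 | intermediate
17 | methyl propiolate | C#CC(=O)OC | starting material
18 | cis-fused bicyclo[6.2.0]decene cyclobutene (C10 and C1 anti to O8) | C/C1=C/[C@@H]2OC(=O)C[C@@H]2[C@H](O[Si](C)(C)C(C)(C)C)[C@@]3(O[Si](C)(C)C(C)(C)C)C(C(=O)OC)=C[C@H]3C1 | intermediate
19 | ring-expanded 9-siloxy diene ester | C/C1=C/[C@@H]2OC(=O)C[C@@H]2[C@H](O[Si](C)(C)C(C)(C)C)/C(O[Si](C)(C)C(C)(C)C)=C(C(=O)OC)\C=C\C1 | intermediate
20 | lithium enolate of the lactone in 19 | C/C1=C/[C@@H]2OC([O-])=C[C@@H]2[C@H](O[Si](C)(C)C(C)(C)C)/C(O[Si](C)(C)C(C)(C)C)=C(C(=O)OC)\C=C\C1.[Li+] | intermediate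
21 | C11 dimethylaminomethyl lactone | C/C1=C/[C@@H]2OC(=O)[C@@H](CN(C)C)[C@@H]2[C@H](O[Si](C)(C)C(C)(C)C)/C(O[Si](C)(C)C(C)(C)C)=C(C(=O)OC)\C=C\C1 | intermediate
22 | deconjugated β-keto ester, C10 epimers, C1=C2 trans | C/C1=C/[C@@H]2OC(=O)[C@@H](CN(C)C)[C@@H]2[C@H](O[Si](C)(C)C(C)(C)C)C(=O)C(C(=O)OC)/C=C/C1 | intermediate
23 | alkylidene keto ester, C9 and C2 cis | C/C1=C/[C@@H]2OC(=O)[C@@H](CN(C)C)[C@@H]2[C@H](O[Si](C)(C)C(C)(C)C)C(=O)/C(C(=O)OC)=C\CC1 | intermediate
24 | 9S allylic alcohol | C/C1=C/[C@@H]2OC(=O)[C@@H](CN(C)C)[C@@H]2[C@H](O[Si](C)(C)C(C)(C)C)[C@@H](O)/C(C(=O)OC)=C\CC1 | intermediate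
25 | C9 acetate | C/C1=C/[C@@H]2OC(=O)[C@@H](CN(C)C)[C@@H]2[C@H](O[Si](C)(C)C(C)(C)C)[C@@H](OC(C)=O)/C(C(=O)OC)=C\CC1 | intermediate
26 | C8 alcohol | C/C1=C/[C@@H]2OC(=O)[C@@H](CN(C)C)[C@@H]2[C@H](O)[C@@H](OC(C)=O)/C(C(=O)OC)=C\CC1 | intermediate
27 | (R)-2-methylglycidol | OC[C@]1(C)CO1 | starting material
28 | (S)-2-methyloxirane-2-carboxylic acid | OC(=O)[C@]1(C)CO1 | intermediate
29 | mixed anhydride of 28 and 2-methyl-6-nitrobenzoic acid | Cc1cccc([N+](=O)[O-])c1C(=O)OC(=O)[C@]1(C)CO1 | intermediate
30 | C8 (S)-2-methylglycidate | C/C1=C/[C@@H]2OC(=O)[C@@H](CN(C)C)[C@@H]2[C@H](OC(=O)[C@]3(C)CO3)[C@@H](OC(C)=O)/C(C(=O)OC)=C\CC1 | intermediate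
31 | C13 trimethylammonium iodide | C/C1=C/[C@@H]2OC(=O)[C@@H](C[N+](C)(C)C)[C@@H]2[C@H](OC(=O)[C@]3(C)CO3)[C@@H](OC(C)=O)/C(C(=O)OC)=C\CC1.[I-] | intermediate
32 | α-methylene lactone, C4=C5 still an alkene | C/C1=C/[C@@H]2OC(=O)C(=C)[C@@H]2[C@H](OC(=O)[C@]3(C)CO3)[C@@H](OC(C)=O)/C(C(=O)OC)=C\CC1 | intermediate
33 | CNP0274195.1 | C=C1C(=O)O[C@@H]2[C@H]1[C@H](OC(=O)[C@]1(C)CO1)[C@@H](OC(C)=O)/C(C(=O)OC)=C\CC[C@@]1(C)O[C@@H]21 | target

Total step count: 22. Longest linear sequence: 21 (steps 1–18 and 20–22; step 19 is a one-step side branch).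

Steps most likely to fail

Step 13. Several things could go wrong:
- The cycloaddition may stop at the open-chain Michael stage through silyl transfer.
- The Lewis acid may isomerise the skipped diene.
- The heating needed for ring opening may start a [1,5]-hydrogen shift that flattens C8.

The fallback changes the donor while keeping the same bonds and rings. It sets out from ketone 15. Pyrrolidine and TiCl4 give the less substituted C9=C2 pyrrolidine enamine F1. This adds methyl propiolate without any Lewis acid (the enamine–alkynoate ring enlargement) to give the aminocyclobutene F2. F2 opens at or below room temperature to the ten-membered 9-pyrrolidinyl diene ester F3. Aminomethylation of the lactone as in step 14 gives the Mannich base F4. Buffered aqueous acetic acid then hydrolyses the dienamine, and the route is rejoined at 23 (through 22).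

Step 11. Intermolecular metathesis of the vinyl group may lead to oligomers. The catalyst may be tied up by the C9 carbonyl, or it may decay before the 1,1-disubstituted alkene is engaged. The fallback changes the substrate rather than the catalyst. It sets out from 14. Borohydride reduction gives the C9 carbinol diene F5 (drawn as the Felkin epimer; the configuration is immaterial). The tetrahedral, non-chelating C9 in F5 lowers the strain of the forming ring. Ring closure gives the cyclooctenol F6, and Dess–Martin oxidation returns to 15.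

Step 16. The ring conformation may override the Felkin–Anh preference and turn the wrong face of C9 outward, which would give poor or inverted facial selectivity. The fallback replaces substrate control by reagent control. It sets out from 23 and uses oxazaborolidine-catalysed borane reduction (Corey–Bakshi–Shibata). The catalyst enantiomer is chosen to deliver hydride to the Re face of C9. The route returns at 24, and no new compound arises (F0).

Further compounds
F1 | step 13 | C9=C2 pyrrolidine enamine of 15 | C/C1=C/[C@@H]2OC(=O)C[C@@H]2[C@H](O[Si](C)(C)C(C)(C)C)/C(N3CCCC3)=C\C1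
F2 | step 13 | cis-fused 9-pyrrolidinyl cyclobutene | C/C1=C/[C@@H]2OC(=O)C[C@@H]2[C@H](O[Si](C)(C)C(C)(C)C)[C@@]3(N4CCCC4)C(C(=O)OC)=C[C@H]3C1
F3 | step 13 | ten-membered 9-pyrrolidinyl diene ester | C/C1=C/[C@@H]2OC(=O)C[C@@H]2[C@H](O[Si](C)(C)C(C)(C)C)/C(N3CCCC3)=C(C(=O)OC)\C=C\C1
F4 | step 13 | C11 dimethylaminomethyl derivative of F3 | C/C1=C/[C@@H]2OC(=O)[C@@H](CN(C)C)[C@@H]2[C@H](O[Si](C)(C)C(C)(C)C)/C(N3CCCC3)=C(C(=O)OC)\C=C\C1
F5 | step 11 | C9 carbinol of diene 14 | C=C(C)CC[C@H](O)[C@@H](O[Si](C)(C)C(C)(C)C)[C@H]1CC(=O)O[C@H]1C=C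
F6 | step 11 | lactone-fused cyclooctenol | C/C1=C/[C@@H]2OC(=O)C[C@@H]2[C@H](O[Si](C)(C)C(C)(C)C)[C@@H](O)CC1
F0 | step 16 | none | none
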